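## Retrosynthetic overview

- **Feature the strategy rests on:** plagilin is a symmetric biphenyl made of two catechol rings joined C1–C1'. This bond lies para to the oxygen on C4/C4' and next to the 3-methoxyphenethyl arms on C2/C2'. The para-oxygen relationship makes the bond reachable by oxidative C–H/C–H dimerisation of a simple catechol diether.
- **Disconnections:** (a) the four OH groups come from O-benzyl ethers and both CH2CH2 bridges from C≡C units, all in one hydrogenation. (b) Both C2–C(sp) bonds come from a two-directional Sonogashira coupling of a 2,2'-dibromobiphenyl with 3-ethynylanisole. (c) The C1–C1' bond comes from dehydrodimerisation of 1,2-bis(benzyloxy)-4-bromobenzene.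
- **Order of events:** the biaryl bond is made while the arms are still absent. A finished bibenzyl monomer would offer its anisole ring for intramolecular coupling to a 9,10-dihydrophenanthrene. Bromine occupies the future arm position during the oxidation and later serves as the coupling handle.
- **Rings:** no ring is formed, since all four benzene rings are bought. The bond order is biaryl, then two aryl–alkynyl bonds, then reduction and deprotection.

Key step: step 2

Remark on the chemistry: the biaryl axis carries only two ortho CH2CH2 arms and is taken as freely rotating at room temperature. This agrees with the SMILES, which has no axial descriptor, so there is no stereochemistry to set. Alkyne 8 is also sold, so steps 3 and 4 can be skipped if it is bought.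

## Route

Step 1
Reactants: 1 4-bromocatechol; 2 benzyl bromide
Product: 3 1,2-bis(benzyloxy)-4-bromobenzene
Conditions: K2CO3 (3 equiv), 2 (2.3 equiv), DMF, N2, 60 °C
Reagents that add atoms: none
Why: Williamson ether synthesis, in which both phenoxides formed with K2CO3 displace bromide from the primary benzylic halide by SN2, while exclusion of air keeps the free catechol from oxidising before it is capped.

Step 2
Reactants: 3 1,2-bis(benzyloxy)-4-bromobenzene (two molecules)
Product: 4 2,2'-dibromo-4,4',5,5'-tetrakis(benzyloxy)biphenyl
Conditions: PhI(OCOCF3)2 (0.55 equiv), BF3·OEt2 (1.1 equiv), CH2Cl2, −78 °C, then aq. NaHCO3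
Reagents that add atoms: none
Why: BF3 abstracts trifluoroacetate from PhI(OCOCF3)2, the resulting cationic trivalent iodine species forms a charge-transfer complex with the electron-rich ring of 3 and removes one electron, neutral 3 then bonds through its C5 to C5 of the radical cation, and a second one-electron oxidation with loss of the two C5 protons rearomatises both rings to give the C1–C1' bond of 4. The closest known reaction type is the Scholl-type dehydrodimerisation of 4-bromoveratrole and other 4-halo-1,2-dialkoxybenzenes to 2,2'-dihalo-4,4',5,5'-tetraalkoxybiphenyls with this same reagent pair or with MoCl5, so only the O-alkyl group is changed here. The bond forms between two separate molecules, hence no ring is closed, and neither a stereocentre nor a stable axis results. The selectivity needed is C5 against C3 and C6: C5 sits para to the oxygen on C2, where the spin density of the radical cation and the nucleophilicity of the neutral partner both peak, whereas C3 is wedged between bromine and a benzyloxy group and C6 has only an ortho oxygen to support it. Growth beyond the dimer should be held back because the two ortho bromines twist 4 out of conjugation and raise its oxidation potential above that of 3, and because only about half an equivalent of oxidant is offered. The donor-free phenyl rings of the benzyl groups lie outside the oxidation window of the reagent, and −78 °C keeps BF3 from cleaving the ethers.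

Step 3
Reactants: 5 3-iodoanisole; 6 trimethylsilylacetylene
Product: 7 [(3-methoxyphenyl)ethynyl]trimethylsilane
Conditions: PdCl2(PPh3)2 (cat.), CuI (cat.), Et3N, THF, rt
Reagents that add atoms: none
Why: Sonogashira coupling, in which the aryl iodide adds to zerovalent palladium at room temperature and the copper acetylide formed from 6 with CuI and Et3N hands over the alkynyl group, the silyl cap excluding a second arylation.

Step 4
Reactants: 7 [(3-methoxyphenyl)ethynyl]trimethylsilane
Product: 8 3-ethynylanisole
Conditions: K2CO3 (cat.), MeOH, rt
Reagents that add atoms: none
Why: Base-catalysed protodesilylation, in which methoxide attacks silicon, the acetylide leaves and is protonated by methanol, and the aryl methyl ether is inert.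

Step 5
Reactants: 4 2,2'-dibromo-4,4',5,5'-tetrakis(benzyloxy)biphenyl; 8 3-ethynylanisole (3 equiv)
Product: 10 2,2'-bis[(3-methoxyphenyl)ethynyl]-4,4',5,5'-tetrakis(benzyloxy)biphenyl, via monoalkynyl monobromide 9 (not isolated)
Conditions: PdCl2(MeCN)2 (cat.), XPhos (cat.), Cs2CO3 (5 equiv), degassed MeCN, 80 °C
Reagents that add atoms: none
Why: Twofold copper-free Sonogashira (Heck–Cassar type) alkynylation, in which the bulky electron-rich XPhos gives a monoligated zerovalent palladium able to insert into the electron-rich, ortho-substituted aryl bromides, Cs2CO3 deprotonates the palladium-bound alkyne, and the absence of copper together with an excess of 8 suppresses Glaser dimerisation and drives 9 on to 10.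

Step 6
Reactants: 10 2,2'-bis[(3-methoxyphenyl)ethynyl]-4,4',5,5'-tetrakis(benzyloxy)biphenyl
Product: 12 plagilin, via saturated tetrabenzyl ether 11 (not isolated)
Conditions: H2 (1–4 bar), 10% Pd/C, THF/MeOH, rt; filtration and concentration under argon
Reagents that add atoms: none
Why: Heterogeneous catalytic hydrogenation followed by hydrogenolysis, in which each diarylalkyne takes up two H2 to give the CH2CH2 bridges of 11, the four benzylic C–O bonds are then cleaved to toluene, and the two aryl methyl ethers, which have no benzylic C–O bond, stay, with no stereocentre created.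

## Compound list

1 | 4-bromocatechol | Oc1ccc(Br)cc1O | starting material
2 | benzyl bromide | BrCc1ccccc1 | starting material
3 | 1,2-bis(benzyloxy)-4-bromobenzene | Brc1ccc(OCc2ccccc2)c(OCc2ccccc2)c1 | intermediate
4 | 2,2'-dibromo-4,4',5,5'-tetrakis(benzyloxy)biphenyl | Brc1cc(OCc2ccccc2)c(OCc2ccccc2)cc1-c1cc(OCc2ccccc2)c(OCc2ccccc2)cc1Br | intermediate
5 | 3-iodoanisole | COc1cccc(I)c1 | starting material
6 | trimethylsilylacetylene | C#C[Si](C)(C)C | starting material
7 | [(3-methoxyphenyl)ethynyl]trimethylsilane | COc1cccc(C#C[Si](C)(C)C)c1 | intermediate
8 | 3-ethynylanisole | COc1cccc(C#C)c1 | intermediate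
9 | 2-bromo-2'-[(3-methoxyphenyl)ethynyl]-4,4',5,5'-tetrakis(benzyloxy)biphenyl (not isolated) | COc1cccc(C#Cc2cc(OCc3ccccc3)c(OCc3ccccc3)cc2-c2cc(OCc3ccccc3)c(OCc3ccccc3)cc2Br)c1 | intermediate
10 | 2,2'-bis[(3-methoxyphenyl)ethynyl]-4,4',5,5'-tetrakis(benzyloxy)biphenyl | COc1cccc(C#Cc2cc(OCc3ccccc3)c(OCc3ccccc3)cc2-c2cc(OCc3ccccc3)c(OCc3ccccc3)cc2C#Cc2cccc(OC)c2)c1 | intermediate
11 | 2,2'-bis[2-(3-methoxyphenyl)ethyl]-4,4',5,5'-tetrakis(benzyloxy)biphenyl (not isolated) | COc1cccc(CCc2cc(OCc3ccccc3)c(OCc3ccccc3)cc2-c2cc(OCc3ccccc3)c(OCc3ccccc3)cc2CCc2cccc(OC)c2)c1 | intermediate
12 | plagilin, 2,2'-bis[2-(3-methoxyphenyl)ethyl]biphenyl-4,4',5,5'-tetraol | COc1cccc(CCc2cc(O)c(O)cc2-c2cc(O)c(O)cc2CCc2cccc(OC)c2)c1 | target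

## Step count and risks

Total step count: 6.
Longest linear sequence: 4 steps (1 → 3 → 4 → 10 → 12). The alkyne branch 5 → 7 → 8 → 10 → 12 is equally long.

Steps most likely to fail:

**Step 2 (oxidative dimerisation).**
- What may go wrong:
  - Fragmentation of the radical cation at a benzylic C–O bond, or Lewis-acid debenzylation.
  - Further oxidation of the freed phenols.
  - Continued coupling past the dimer.
- Fallback: it sets out from 3 and replaces the C–H/C–H oxidation by a prefunctionalised reductive coupling.
  - Electrophilic iodination with N-iodosuccinimide and catalytic CF3CO2H in MeCN should enter the same para-to-oxygen position and give 1,2-bis(benzyloxy)-4-bromo-5-iodobenzene F1.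
  - An Ullmann homocoupling with activated Cu powder in DMF at about 140 °C should then engage only the weaker carbon–iodine bond.
  - The route is rejoined at 4.

**Step 5 (twofold Sonogashira).**
- What may go wrong:
  - Sluggish oxidative addition into the electron-rich, hindered bromides.
  - Stalling after the first coupling.
  - Intramolecular 5-exo-dig carbopalladation of the arylpalladium species derived from 9 onto the alkyne already installed on the other ring, competing with the second alkynylation.
- Fallback: it sets out from 4 and builds the two-carbon links by olefination instead of cross-coupling.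
  - Double bromine–lithium exchange with n-BuLi in THF at −78 °C should give 2,2'-dilithio-4,4',5,5'-tetrakis(benzyloxy)biphenyl F2.
  - Quenching with DMF should give 4,4',5,5'-tetrakis(benzyloxy)biphenyl-2,2'-dicarbaldehyde F3.
  - A double Wittig reaction with the ylide from (3-methoxybenzyl)triphenylphosphonium chloride and KOt-Bu in THF should give 2,2'-bis[2-(3-methoxyphenyl)ethenyl]-4,4',5,5'-tetrakis(benzyloxy)biphenyl F4. Its alkene geometry does not matter.
  - Hydrogenation over Pd/C as in step 6 passes through 11 and comes back to the route at 12.

**Step 6 (global hydrogenation).**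
- What may go wrong:
  - Incomplete hydrogenolysis of the four benzyl ethers as the polarity and solubility of the partly deprotected material change.
  - Catalyst deactivation.
  - Air oxidation of the two catechols during work-up.
- Fallback: it sets out from 10 and splits the two tasks between unrelated reagents.
  - Hydrogenation over Pd/C in THF/MeOH with added pyridine suppresses cleavage of phenolic benzyl ethers, so the reaction should stop at 11, which is then isolated.
  - The benzyl groups are then removed without hydrogen, using BCl3 and pentamethylbenzene as cation scavenger in CH2Cl2 at −78 °C. The aryl methyl ethers survive these conditions.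
  - The route is rejoined at 12. This fallback makes no compound outside the list (entry F0).

## Further compounds

F1 | step 2 | 1,2-bis(benzyloxy)-4-bromo-5-iodobenzene | Brc1cc(OCc2ccccc2)c(OCc2ccccc2)cc1I
F2 | step 5 | 2,2'-dilithio-4,4',5,5'-tetrakis(benzyloxy)biphenyl | [Li]c1cc(OCc2ccccc2)c(OCc2ccccc2)cc1-c1cc(OCc2ccccc2)c(OCc2ccccc2)cc1[Li]
F3 | step 5 | 4,4',5,5'-tetrakis(benzyloxy)biphenyl-2,2'-dicarbaldehyde | O=Cc1cc(OCc2ccccc2)c(OCc2ccccc2)cc1-c1cc(OCc2ccccc2)c(OCc2ccccc2)cc1C=O
F4 | step 5 | 2,2'-bis[2-(3-methoxyphenyl)ethenyl]-4,4',5,5'-tetrakis(benzyloxy)biphenyl (mixture of alkene geometries) | COc1cccc(C=Cc2cc(OCc3ccccc3)c(OCc3ccccc3)cc2-c2cc(OCc3ccccc3)c(OCc3ccccc3)cc2C=Cc2cccc(OC)c2)c1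
F0 | step 6 | none | none
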